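**Strategy.** The macrolactam is opened at C7–C8 (ansamycin numbering: amide carbonyl C1, aryl carbons C16–C21), the bond joining the carbamate-bearing carbinol to the trisubstituted olefin, far from the anilide. A zerovalent-nickel/N-heterocyclic-carbene reductive coupling of a C8≡C9 methyl alkyne with a C7 α-methoxy aldehyde closes the 19-membered ring, creates the (E)-C8=C9 olefin by syn addition and delivers the C7 allylic oxygen in one operation. It exploits the allylic carbinol C7 flanked by the C8(Me)=C9 olefin inside the ansa ring. The precursor is an open-chain anilide ynal made from an aryl alkyne fragment (C8–C21) and a C1–C7 enoate; C7 is finally fixed by oxidation and reagent-controlled reduction.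

Key step: step 22

Remark: in this numbering the target is 2E,6S,7S,8E,10S,11R,12S,14S,15R; TIPS = triisopropylsilyl, TBS = tert-butyldimethylsilyl, PMB = 4-methoxybenzyl.

**Allenylstannane (steps 1–3)**

Step 1
Reactants: 1 pent-3-yn-2-one
Product: 2 (S)-pent-3-yn-2-ol
Conditions: RuCl[(S,S)-TsDPEN](p-cymene) (1 mol%), i-PrOH, rt
Reagents that add atoms: none
Why: Noyori-type asymmetric transfer hydrogenation of an ynone, in which the (S,S)-diamine ruthenium hydride distinguishes the alkynyl from the methyl flank and should give the (S) carbinol.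

Step 2
Reactants: 2 (S)-pent-3-yn-2-ol
Product: 3 (S)-pent-3-yn-2-yl methanesulfonate
Conditions: MsCl, Et3N, CH2Cl2, −78 °C
Reagents that add atoms: methanesulfonyl chloride, CS(=O)(=O)Cl
Why: O-sulfonylation that leaves the stereocenter untouched.

Step 3
Reactants: 3 (S)-pent-3-yn-2-yl methanesulfonate
Product: 4 (M)-tributyl(penta-2,3-dien-2-yl)stannane
Conditions: Bu3SnH, LiN(i-Pr)2, THF, −78 °C; CuBr·SMe2; then 3, −78 °C
Reagents that add atoms: tributyltin hydride, CCCC[SnH](CCCC)CCCC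
Why: anti-SN2′ displacement of the propargylic mesylate by the stannylcopper reagent, which should transfer the (S) center into the (M) allene axis.

**Aryl alkyne fragment, C8–C21 (steps 4–15)**

Step 4
Reactants: 5 3-hydroxy-5-nitrobenzaldehyde
Product: 6 3-nitro-5-(triisopropylsilyloxy)benzaldehyde
Conditions: TIPSCl, imidazole, DMF, rt
Reagents that add atoms: chlorotriisopropylsilane, CC(C)[Si](Cl)(C(C)C)C(C)C
Why: silylation of the phenol with a base-robust silyl group that is removed only in the last step.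

Step 5
Reactants: 6 3-nitro-5-(triisopropylsilyloxy)benzaldehyde
Product: 7 (1R,2S)-2-methyl-1-[3-nitro-5-(triisopropylsilyloxy)phenyl]but-3-en-1-ol
Conditions: (Z)-crotylboronic acid pinacol ester (1.2 equiv), (R)-TRIP phosphoric acid (5 mol%), 4 Å MS, toluene, −30 °C
Reagents that add atoms: (Z)-crotylboronic acid pinacol ester, C/C=C\CB1OC(C)(C)C(C)(C)O1
Why: chiral phosphoric acid-catalysed crotylboration through a closed chair transition state, in which the Z-crotyl geometry should give the 14,15-syn relationship and the (R)-catalyst should select the aldehyde Re face (15R, 14S).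

Step 6
Reactants: 7 (1R,2S)-2-methyl-1-[3-nitro-5-(triisopropylsilyloxy)phenyl]but-3-en-1-ol
Product: 8 (5S,6R)-5-methyl-6-[3-nitro-5-(triisopropylsilyloxy)phenyl]oxan-2-ol (lactol, both anomers)
Conditions: Rh(CO)2(acac) (1 mol%), Xantphos (2 mol%), CO/H2 (1:1, 10 bar), toluene, 60 °C
Reagents that add atoms: carbon monoxide, [C-]#[O+]
Why: linear-selective rhodium hydroformylation of the allylically branched terminal alkene installs C11, and the δ-hydroxy aldehyde should close to the lactol without touching C14 or C15.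

Step 7
Reactants: 8 lactol (5S,6R)-5-methyl-6-[3-nitro-5-(triisopropylsilyloxy)phenyl]oxan-2-ol
Product: 9 (5S,6R)-5-methyl-6-[3-nitro-5-(triisopropylsilyloxy)phenyl]oxan-2-one
Conditions: PhI(OAc)2, TEMPO (10 mol%), CH2Cl2, rt
Reagents that add atoms: none
Why: oxoammonium (TEMPO) oxidation of a lactol to the δ-lactone, which serves as the cyclic template for C12.

Step 8
Reactants: 9 (5S,6R)-5-methyl-6-[3-nitro-5-(triisopropylsilyloxy)phenyl]oxan-2-one
Product: 11 (3S,5S,6R)-3-hydroxy-5-methyl-6-[3-nitro-5-(triisopropylsilyloxy)phenyl]oxan-2-one, via potassium lactone enolate 10 (not isolated)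
Conditions: KN(SiMe3)2, THF, −78 °C; then trans-2-(phenylsulfonyl)-3-phenyloxaziridine, −78 °C; AcOH quench
Reagents that add atoms: trans-2-(phenylsulfonyl)-3-phenyloxaziridine, O=S(=O)(c1ccccc1)N1OC1c1ccccc1
Why: enolate oxidation with an N-sulfonyloxaziridine, in which the oxidant should approach the lactone enolate on the face opposite the cis-disposed C14 methyl and C15 aryl groups, giving the 12S (3,5-trans, equatorial) alcohol by substrate control.

Step 9
Reactants: 11 (3S,5S,6R)-3-hydroxy lactone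
Product: 12 (3S,5S,6R)-3-methoxy-5-methyl-6-[3-nitro-5-(triisopropylsilyloxy)phenyl]oxan-2-one
Conditions: Me3OBF4, 1,8-bis(dimethylamino)naphthalene, 4 Å MS, CH2Cl2, rt
Reagents that add atoms: trimethyloxonium tetrafluoroborate, C[O+](C)C.F[B-](F)(F)F
Why: O-methylation with a Meerwein salt under non-enolizing conditions, so the new α-stereocenter and the lactone are preserved.

Step 10
Reactants: 12 (3S,5S,6R)-3-methoxy lactone
Product: 13 (2S,4S,5R)-5-hydroxy-N,2-dimethoxy-N,4-dimethyl-5-[3-nitro-5-(triisopropylsilyloxy)phenyl]pentanamide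
Conditions: MeNH(OMe)·HCl, Me3Al, CH2Cl2, 0 °C → rt
Reagents that add atoms: N,O-dimethylhydroxylamine hydrochloride, CNOC.Cl
Why: aluminium amide aminolysis of the lactone (Weinreb amide formation) opens the template and frees the C15 hydroxyl.

Step 11
Reactants: 13 hydroxy Weinreb amide
Product: 14 (2S,4S,5R)-5-(tert-butyldimethylsilyloxy)-N,2-dimethoxy-N,4-dimethyl-5-[3-nitro-5-(triisopropylsilyloxy)phenyl]pentanamide
Conditions: TBSOTf, 2,6-lutidine, CH2Cl2, −78 → 0 °C
Reagents that add atoms: tert-butyldimethylsilyl triflate, CC(C)(C)[Si](C)(C)OS(=O)(=O)C(F)(F)F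
Why: silylation of the benzylic alcohol prevents relactonization and protects C15–OH to the end.

Step 12
Reactants: 14 silylated Weinreb amide
Product: 15 (2S,4S,5R)-5-(tert-butyldimethylsilyloxy)-2-methoxy-4-methyl-5-[3-nitro-5-(triisopropylsilyloxy)phenyl]pentanal
Conditions: i-Bu2AlH, THF, −78 °C
Reagents that add atoms: none
Why: hydride reduction of a Weinreb amide stops at the chelated tetrahedral intermediate and should release the C11 α-methoxy aldehyde on work-up without epimerizing C12.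

Step 13
Reactants: 15 C11 aldehyde; 4 (M)-tributyl(penta-2,3-dien-2-yl)stannane
Product: 16 (1R,2S,4S,5R,6S)-1-(tert-butyldimethylsilyloxy)-4-methoxy-2,6-dimethyl-1-[3-nitro-5-(triisopropylsilyloxy)phenyl]non-7-yn-5-ol
Conditions: BF3·OEt2, CH2Cl2, −78 °C
Reagents that add atoms: none
Why: BF3-promoted anti-SE2′ addition of the chiral allenylstannane through an open transition state, in which the (M) axis sets 10S, the open arrangement gives 10,11-syn and Felkin–Anh attack anti to the C12 methoxy group gives 11,12-anti (11R), a matched pairing that also installs the C8≡C9 methyl alkyne.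

Step 14
Reactants: 16 homopropargylic alcohol
Product: 17 (1R,2S,4S,5R,6S)-1,5-bis(tert-butyldimethylsilyloxy)-4-methoxy-2,6-dimethyl-1-[3-nitro-5-(triisopropylsilyloxy)phenyl]non-7-yne
Conditions: TBSOTf, 2,6-lutidine, CH2Cl2, 0 °C
Reagents that add atoms: tert-butyldimethylsilyl triflate, CC(C)(C)[Si](C)(C)OS(=O)(=O)C(F)(F)F
Why: silylation of the hindered C11 hydroxyl so that only C7 carries a free or carbamoylated oxygen later.

Step 15
Reactants: 17 nitroarene
Product: 18 3-[(1R,2S,4S,5R,6S)-1,5-bis(tert-butyldimethylsilyloxy)-4-methoxy-2,6-dimethylnon-7-yn-1-yl]-5-(triisopropylsilyloxy)aniline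
Conditions: Fe powder, NH4Cl, EtOH/H2O (4:1), 70 °C
Reagents that add atoms: none
Why: neutral dissolving-metal (Béchamp-type) reduction of the nitro group, which should leave the internal alkyne and the silyl ethers intact.

**C1–C7 enoate (steps 16–18)**

Step 16
Reactants: 19 (S)-2-[(4-methoxybenzyloxy)methyl]oxirane
Product: 20 (S)-1-(4-methoxybenzyloxy)hex-5-en-2-ol
Conditions: allylMgBr, CuI (10 mol%), THF, −40 °C
Reagents that add atoms: allylmagnesium bromide, C=CC[Mg]Br
Why: copper-catalysed Grignard opening of the terminal epoxide at its CH2 terminus, so the purchased C6 stereocenter is retained.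

Step 17
Reactants: 20 (S)-1-(4-methoxybenzyloxy)hex-5-en-2-ol
Product: 21 (S)-2-methoxy-1-(4-methoxybenzyloxy)hex-5-ene
Conditions: NaH, MeI, THF, 0 °C → rt
Reagents that add atoms: iodomethane, CI
Why: Williamson etherification installs the C6 methyl ether.

Step 18
Reactants: 21 (S)-2-methoxy-1-(4-methoxybenzyloxy)hex-5-ene
Product: 22 methyl (2E,6S)-6-methoxy-7-(4-methoxybenzyloxy)-2-methylhept-2-enoate
Conditions: methyl methacrylate (10 equiv), second-generation Hoveyda–Grubbs catalyst (5 mol%), CH2Cl2, 40 °C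
Reagents that add atoms: methyl methacrylate, COC(=O)C(C)=C
Why: olefin cross-metathesis with a 1,1-disubstituted acrylate, which should give the thermodynamically favoured (E)-trisubstituted C2=C3 enoate.

**Assembly, ring closure and endgame (steps 19–26)**

Step 19
Reactants: 18 aniline fragment; 22 methyl enoate
Product: 23 (2E,6S)-N-{3-[(1R,2S,4S,5R,6S)-1,5-bis(tert-butyldimethylsilyloxy)-4-methoxy-2,6-dimethylnon-7-yn-1-yl]-5-(triisopropylsilyloxy)phenyl}-6-methoxy-7-(4-methoxybenzyloxy)-2-methylhept-2-enamide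
Conditions: Me3Al (3 equiv), toluene, 0 → 60 °C
Reagents that add atoms: none
Why: aluminium amide-mediated aminolysis of the ester by the dimethylaluminium anilide (Weinreb amidation) forms the anilide directly, without an acid chloride.

Step 20
Reactants: 23 PMB-protected seco anilide
Product: 24 the corresponding (2E,6S)-7-hydroxy-6-methoxy-2-methylhept-2-enamide (seco alcohol)
Conditions: DDQ, CH2Cl2/pH 7 buffer (10:1), 0 °C
Reagents that add atoms: none
Why: oxidative cleavage of the PMB ether by DDQ, which should spare the silyl ethers, the alkyne and the anilide.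

Step 21
Reactants: 24 seco alcohol
Product: 25 the corresponding (2E,6S)-6-methoxy-2-methyl-7-oxohept-2-enamide (seco ynal)
Conditions: Dess–Martin periodinane, NaHCO3, CH2Cl2, 0 °C → rt
Reagents that add atoms: none
Why: buffered Dess–Martin oxidation to the C7 α-methoxy aldehyde, used at once to avoid epimerization at C6.

Step 22
Reactants: 25 seco ynal
Product: 27 macrolactam (2E,6S,7R,8E,10S,11R,12S,14S,15R)-7-hydroxy-11,15-bis(tert-butyldimethylsilyloxy)-18-(triisopropylsilyloxy) (7R shown as the expected major epimer), via macrocyclic C7 triethylsilyl ether 26 (not isolated)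
Conditions: Ni(cod)2 (20 mol%), IMes·HCl (20 mol%), KOt-Bu (20 mol%), Et3SiH (3 equiv), THF, 0.002 M, syringe-pump addition of 25 over 8 h, rt; then PPTS, MeOH, rt
Reagents that add atoms: triethylsilane, CC[SiH](CC)CC (its silyl group is carried only by 26)
Why: Zerovalent nickel with IMes binds the C8≡C9 alkyne and the C7 aldehyde, and oxidative cyclization gives an oxanickelacyclopentene containing the new C7–C8 bond; σ-bond metathesis with Et3SiH and C–H reductive elimination place hydrogen on C9 cis to C7 and release the C7 triethylsilyl ether 26, which PPTS/MeOH cleaves in the same flask. The closest known reaction type is the nickel-catalysed reductive macrocyclization of ynals (aldehyde–alkyne reductive coupling). The 19-membered ring closes in the endocyclic mode, both alkyne carbons ending in the ring, under slow addition at high dilution. The (E) geometry of C8=C9 follows from syn addition of C7 and H across the alkyne; the new C7 center forms under Felkin–Anh control of the C6 methoxy group, which predicts the 6,7-anti (7R) epimer, so its configuration is not relied upon and is reset in steps 23 and 24. The step needs bond formation at C8 and not at C9, secured by the small carbene ligand together with the size difference between the C8 methyl and the α-branched C10 substituent, and it needs the alkyne to react in preference to the trisubstituted, amide-conjugated C2=C3 olefin.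

Step 23
Reactants: 27 macrocyclic C7 alcohol
Product: 28 macrocyclic C7 enone (2E,6S,8E,10S,11R,12S,14S,15R)
Conditions: Dess–Martin periodinane, NaHCO3, CH2Cl2, 0 °C
Reagents that add atoms: none
Why: Dess–Martin oxidation of the allylic alcohol converges both C7 epimers on one α′-methoxy enone under buffered conditions that should not epimerize C6.

Step 24
Reactants: 28 macrocyclic C7 enone
Product: 29 macrolactam (2E,6S,7S,8E,10S,11R,12S,14S,15R)-7-hydroxy-11,15-bis(tert-butyldimethylsilyloxy)-18-(triisopropylsilyloxy)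
Conditions: (S)-2-methyl-CBS-oxazaborolidine (1.5 equiv), catecholborane, toluene, −78 °C
Reagents that add atoms: none
Why: Corey–Bakshi–Shibata reduction, in which the (S)-oxazaborolidine treats the α-methylalkenyl flank as the large group and should deliver hydride to give 7S, reinforced by the Felkin–Anh preference (hydride anti to the C6 methoxy group) for the 6,7-syn alcohol.

Step 25
Reactants: 29 (7S) alcohol
Product: 31 7-O-carbamoyl macrolactam (silyl ethers at C11, C15 and C18 retained), via N-trichloroacetyl carbamate 30 (not isolated)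
Conditions: Cl3CC(O)NCO, CH2Cl2, 0 °C; then neutral Al2O3 (6% H2O), rt
Reagents that add atoms: trichloroacetyl isocyanate, O=C=NC(=O)C(Cl)(Cl)Cl
Why: acyl isocyanate carbamoylation of the only free hydroxyl with retention at C7, followed by hydrolytic loss of the trichloroacetyl group on alumina without base that could cleave the aryl silyl ether.

Step 26
Reactants: 31 protected carbamate
Product: 32 target, (2E,6S,7S,8E,10S,11R,12S,14S,15R)-7-O-carbamoyl-11,15,18-trihydroxy-6,12-dimethoxy-2,8,10,14-tetramethyl 19-membered ansa lactam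
Conditions: HF·pyridine, pyridine, THF, 0 °C → rt
Reagents that add atoms: none
Why: buffered fluoride desilylation should remove the aryl and both secondary silyl ethers while leaving the allylic carbamate, the olefins and the benzylic alcohol intact.

**Compound list**

1 | pent-3-yn-2-one | CC#CC(C)=O | starting material
2 | (S)-pent-3-yn-2-ol | CC#C[C@H](C)O | intermediate
3 | (S)-pent-3-yn-2-yl methanesulfonate | CC#C[C@H](C)OS(C)(=O)=O | intermediate
4 | (M)-tributyl(penta-2,3-dien-2-yl)stannane | CC([H])=[C@]=C(C)[Sn](CCCC)(CCCC)CCCC | intermediate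
5 | 3-hydroxy-5-nitrobenzaldehyde | O=Cc1cc(O)cc(c1)[N+](=O)[O-] | starting material
6 | 3-nitro-5-(triisopropylsilyloxy)benzaldehyde | O=Cc1cc(O[Si](C(C)C)(C(C)C)C(C)C)cc(c1)[N+](=O)[O-] | intermediate
7 | (1R,2S)-2-methyl-1-[3-nitro-5-(triisopropylsilyloxy)phenyl]but-3-en-1-ol | C=C[C@H](C)[C@@H](O)c1cc(O[Si](C(C)C)(C(C)C)C(C)C)cc(c1)[N+](=O)[O-] | intermediate
8 | (5S,6R)-5-methyl-6-[3-nitro-5-(triisopropylsilyloxy)phenyl]oxan-2-ol (anomer mixture) | OC1CC[C@H](C)[C@@H](O1)c2cc(O[Si](C(C)C)(C(C)C)C(C)C)cc(c2)[N+](=O)[O-] | intermediate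
9 | (5S,6R)-5-methyl-6-[3-nitro-5-(triisopropylsilyloxy)phenyl]oxan-2-one | O=C1CC[C@H](C)[C@@H](O1)c2cc(O[Si](C(C)C)(C(C)C)C(C)C)cc(c2)[N+](=O)[O-] | intermediate
10 | potassium enolate of lactone 9 | [K+].[O-]C1=CC[C@H](C)[C@@H](O1)c2cc(O[Si](C(C)C)(C(C)C)C(C)C)cc(c2)[N+](=O)[O-] | intermediate
11 | (3S,5S,6R)-3-hydroxy-5-methyl-6-[3-nitro-5-(triisopropylsilyloxy)phenyl]oxan-2-one | O[C@H]1C[C@H](C)[C@@H](OC1=O)c2cc(O[Si](C(C)C)(C(C)C)C(C)C)cc(c2)[N+](=O)[O-] | intermediate
12 | (3S,5S,6R)-3-methoxy-5-methyl-6-[3-nitro-5-(triisopropylsilyloxy)phenyl]oxan-2-one | CO[C@H]1C[C@H](C)[C@@H](OC1=O)c2cc(O[Si](C(C)C)(C(C)C)C(C)C)cc(c2)[N+](=O)[O-] | intermediate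
13 | (2S,4S,5R)-5-hydroxy-N,2-dimethoxy-N,4-dimethyl-5-[3-nitro-5-(triisopropylsilyloxy)phenyl]pentanamide | CO[C@H](C(=O)N(C)OC)C[C@H](C)[C@@H](O)c1cc(O[Si](C(C)C)(C(C)C)C(C)C)cc(c1)[N+](=O)[O-] | intermediate
14 | (2S,4S,5R)-5-(tert-butyldimethylsilyloxy)-N,2-dimethoxy-N,4-dimethyl-5-[3-nitro-5-(triisopropylsilyloxy)phenyl]pentanamide | CO[C@H](C(=O)N(C)OC)C[C@H](C)[C@@H](O[Si](C)(C)C(C)(C)C)c1cc(O[Si](C(C)C)(C(C)C)C(C)C)cc(c1)[N+](=O)[O-] | intermediate
15 | (2S,4S,5R)-5-(tert-butyldimethylsilyloxy)-2-methoxy-4-methyl-5-[3-nitro-5-(triisopropylsilyloxy)phenyl]pentanal | CO[C@H](C=O)C[C@H](C)[C@@H](O[Si](C)(C)C(C)(C)C)c1cc(O[Si](C(C)C)(C(C)C)C(C)C)cc(c1)[N+](=O)[O-] | intermediate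
16 | (1R,2S,4S,5R,6S)-1-(tert-butyldimethylsilyloxy)-4-methoxy-2,6-dimethyl-1-[3-nitro-5-(triisopropylsilyloxy)phenyl]non-7-yn-5-ol | CO[C@H]([C@H](O)[C@@H](C)C#CC)C[C@H](C)[C@@H](O[Si](C)(C)C(C)(C)C)c1cc(O[Si](C(C)C)(C(C)C)C(C)C)cc(c1)[N+](=O)[O-] | intermediate
17 | (1R,2S,4S,5R,6S)-1,5-bis(tert-butyldimethylsilyloxy)-4-methoxy-2,6-dimethyl-1-[3-nitro-5-(triisopropylsilyloxy)phenyl]non-7-yne | CO[C@H]([C@H](O[Si](C)(C)C(C)(C)C)[C@@H](C)C#CC)C[C@H](C)[C@@H](O[Si](C)(C)C(C)(C)C)c1cc(O[Si](C(C)C)(C(C)C)C(C)C)cc(c1)[N+](=O)[O-] | intermediate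
18 | 3-[(1R,2S,4S,5R,6S)-1,5-bis(tert-butyldimethylsilyloxy)-4-methoxy-2,6-dimethylnon-7-yn-1-yl]-5-(triisopropylsilyloxy)aniline | CO[C@H]([C@H](O[Si](C)(C)C(C)(C)C)[C@@H](C)C#CC)C[C@H](C)[C@@H](O[Si](C)(C)C(C)(C)C)c1cc(O[Si](C(C)C)(C(C)C)C(C)C)cc(N)c1 | intermediate
19 | (S)-2-[(4-methoxybenzyloxy)methyl]oxirane | COc1ccc(COC[C@@H]2CO2)cc1 | starting material
20 | (S)-1-(4-methoxybenzyloxy)hex-5-en-2-ol | C=CCC[C@H](O)COCc1ccc(OC)cc1 | intermediate
21 | (S)-2-methoxy-1-(4-methoxybenzyloxy)hex-5-ene | C=CCC[C@H](OC)COCc1ccc(OC)cc1 | intermediate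
22 | methyl (2E,6S)-6-methoxy-7-(4-methoxybenzyloxy)-2-methylhept-2-enoate | COC(=O)/C(C)=C/CC[C@H](OC)COCc1ccc(OC)cc1 | intermediate
23 | seco anilide, C7 PMB ether | CO[C@H]([C@H](O[Si](C)(C)C(C)(C)C)[C@@H](C)C#CC)C[C@H](C)[C@@H](O[Si](C)(C)C(C)(C)C)c1cc(O[Si](C(C)C)(C(C)C)C(C)C)cc(c1)NC(=O)/C(C)=C/CC[C@H](OC)COCc2ccc(OC)cc2 | intermediate
24 | seco anilide, C7 primary alcohol | CO[C@H]([C@H](O[Si](C)(C)C(C)(C)C)[C@@H](C)C#CC)C[C@H](C)[C@@H](O[Si](C)(C)C(C)(C)C)c1cc(O[Si](C(C)C)(C(C)C)C(C)C)cc(c1)NC(=O)/C(C)=C/CC[C@H](OC)CO | intermediate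
25 | seco ynal, C7 aldehyde | CO[C@H]([C@H](O[Si](C)(C)C(C)(C)C)[C@@H](C)C#CC)C[C@H](C)[C@@H](O[Si](C)(C)C(C)(C)C)c1cc(O[Si](C(C)C)(C(C)C)C(C)C)cc(c1)NC(=O)/C(C)=C/CC[C@H](OC)C=O | intermediate
26 | macrolactam, (7R)-C7 triethylsilyl ether | CO[C@H]1C[C@H](C)[C@@H](O[Si](C)(C)C(C)(C)C)c2cc(O[Si](C(C)C)(C(C)C)C(C)C)cc(c2)NC(=O)/C(C)=C/CC[C@H](OC)[C@H](O[Si](CC)(CC)CC)/C(C)=C/[C@H](C)[C@H]1O[Si](C)(C)C(C)(C)C | intermediate
27 | macrolactam, (7R)-C7 alcohol | CO[C@H]1C[C@H](C)[C@@H](O[Si](C)(C)C(C)(C)C)c2cc(O[Si](C(C)C)(C(C)C)C(C)C)cc(c2)NC(=O)/C(C)=C/CC[C@H](OC)[C@H](O)/C(C)=C/[C@H](C)[C@H]1O[Si](C)(C)C(C)(C)C | intermediate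
28 | macrolactam, C7 enone | CO[C@H]1C[C@H](C)[C@@H](O[Si](C)(C)C(C)(C)C)c2cc(O[Si](C(C)C)(C(C)C)C(C)C)cc(c2)NC(=O)/C(C)=C/CC[C@H](OC)C(=O)/C(C)=C/[C@H](C)[C@H]1O[Si](C)(C)C(C)(C)C | intermediate
29 | macrolactam, (7S)-C7 alcohol | CO[C@H]1C[C@H](C)[C@@H](O[Si](C)(C)C(C)(C)C)c2cc(O[Si](C(C)C)(C(C)C)C(C)C)cc(c2)NC(=O)/C(C)=C/CC[C@H](OC)[C@@H](O)/C(C)=C/[C@H](C)[C@H]1O[Si](C)(C)C(C)(C)C | intermediate
30 | macrolactam, (7S)-C7 N-trichloroacetyl carbamate | CO[C@H]1C[C@H](C)[C@@H](O[Si](C)(C)C(C)(C)C)c2cc(O[Si](C(C)C)(C(C)C)C(C)C)cc(c2)NC(=O)/C(C)=C/CC[C@H](OC)[C@@H](OC(=O)NC(=O)C(Cl)(Cl)Cl)/C(C)=C/[C@H](C)[C@H]1O[Si](C)(C)C(C)(C)C | intermediate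
31 | macrolactam, (7S)-C7 carbamate, tris-silyl ether | CO[C@H]1C[C@H](C)[C@@H](O[Si](C)(C)C(C)(C)C)c2cc(O[Si](C(C)C)(C(C)C)C(C)C)cc(c2)NC(=O)/C(C)=C/CC[C@H](OC)[C@@H](OC(N)=O)/C(C)=C/[C@H](C)[C@H]1O[Si](C)(C)C(C)(C)C | intermediate
32 | CNP0309815.1 | CO[C@H]1C[C@H](C)[C@@H](O)c2cc(O)cc(c2)NC(=O)/C(C)=C/CC[C@H](OC)[C@@H](OC(N)=O)/C(C)=C/[C@H](C)[C@H]1O | target

**Totals.** 26 steps in all; longest linear sequence 20 steps (steps 4–15, then 19–26).

**Steps most likely to fail**

Step 22. Intermolecular oligomerization or simple hydrosilylation of the α-methoxy aldehyde may outrun the slow 19-membered oxidative cyclization, and bond formation at C9 (exocyclic mode) may erode the regioselectivity. The fallback closes the same C7–C8 bond by a Nozaki–Hiyama–Kishi reaction. It sets out from 24: palladium-catalysed hydrostannation (Bu3SnH, PdCl2(PPh3)2, THF) gives the (E)-C8 alkenylstannane F1; iododestannylation (I2, CH2Cl2, 0 °C) gives the (E)-alkenyl iodide F2; Dess–Martin oxidation gives the iodo aldehyde F3; and CrCl2 with catalytic NiCl2 in DMSO/THF at high dilution closes the ring. It comes back to the route at 27, either C7 epimer serving step 23.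

Step 24. Facial discrimination by the oxazaborolidine between the α-methylalkenyl and α-methoxyalkyl flanks may be insufficient, or conjugate reduction may compete. The fallback inverts the Felkin alcohol instead. It sets out from 27 (7R epimer): a Mitsunobu reaction (4-nitrobenzoic acid, PPh3, DIAD, toluene, 0 °C) gives the (7S)-4-nitrobenzoate F4, and brief methanolysis (K2CO3, MeOH, 0 °C) comes back to the route at 29.

Step 8. Facial selectivity in the enolate oxidation may be eroded (approach syn to the C14 methyl and C15 aryl groups), giving the C12 epimer. The fallback replaces kinetic by thermodynamic control. It sets out from 9: the epimeric (3R)-hydroxy lactone F5 formed in the oxidation is methylated as in step 9 to the (3R)-methoxy lactone F6, and DBU (toluene, rt) equilibrates C3 through the lactone enolate to the equatorial 3S epimer, coming back to the route at 12.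

Further compounds
F1 | step 22 | seco alcohol with (E)-C8 tributylstannyl alkene (Sn on C8, trans to C10) | CO[C@H]([C@H](O[Si](C)(C)C(C)(C)C)[C@@H](C)/C=C(\C)[Sn](CCCC)(CCCC)CCCC)C[C@H](C)[C@@H](O[Si](C)(C)C(C)(C)C)c1cc(O[Si](C(C)C)(C(C)C)C(C)C)cc(c1)NC(=O)/C(C)=C/CC[C@H](OC)CO
F2 | step 22 | seco alcohol with (E)-C8 alkenyl iodide | CO[C@H]([C@H](O[Si](C)(C)C(C)(C)C)[C@@H](C)/C=C(\C)I)C[C@H](C)[C@@H](O[Si](C)(C)C(C)(C)C)c1cc(O[Si](C(C)C)(C(C)C)C(C)C)cc(c1)NC(=O)/C(C)=C/CC[C@H](OC)CO
F3 | step 22 | seco C7 aldehyde with (E)-C8 alkenyl iodide | CO[C@H]([C@H](O[Si](C)(C)C(C)(C)C)[C@@H](C)/C=C(\C)I)C[C@H](C)[C@@H](O[Si](C)(C)C(C)(C)C)c1cc(O[Si](C(C)C)(C(C)C)C(C)C)cc(c1)NC(=O)/C(C)=C/CC[C@H](OC)C=O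
F4 | step 24 | macrolactam (7S)-C7 4-nitrobenzoate | CO[C@H]1C[C@H](C)[C@@H](O[Si](C)(C)C(C)(C)C)c2cc(O[Si](C(C)C)(C(C)C)C(C)C)cc(c2)NC(=O)/C(C)=C/CC[C@H](OC)[C@@H](OC(=O)c3ccc(cc3)[N+](=O)[O-])/C(C)=C/[C@H](C)[C@H]1O[Si](C)(C)C(C)(C)C
F5 | step 8 | (3R,5S,6R)-3-hydroxy-5-methyl-6-[3-nitro-5-(triisopropylsilyloxy)phenyl]oxan-2-one | O[C@@H]1C[C@H](C)[C@@H](OC1=O)c2cc(O[Si](C(C)C)(C(C)C)C(C)C)cc(c2)[N+](=O)[O-]
F6 | step 8 | (3R,5S,6R)-3-methoxy-5-methyl-6-[3-nitro-5-(triisopropylsilyloxy)phenyl]oxan-2-one | CO[C@@H]1C[C@H](C)[C@@H](OC1=O)c2cc(O[Si](C(C)C)(C(C)C)C(C)C)cc(c2)[N+](=O)[O-]
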